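## The problem

Target **36** is a 4,9-friedodrimane arylmethane. Drimane numbering is used throughout: ring A is C1–C5 with C10, ring B is C5–C10, C11 is the benzylic CH2, and the arene is C1'–C6'. A trans-decalin carries an exocyclic C4=CH2, methyl groups on C5, C8 and C9, and on C9 the CH2 link to a benzene ring with an O-2' hydrogen sulfate, a free 3'-OH and a 5'-CH2OH. The four stereocentres C5, C8, C9 and C10 are contiguous and all lie on ring B; two are quaternary. The SMILES corresponds to 5β-, 8β- and 9β-methyl with 10α-H, that is (5S,8S,9R,10S). Because the centres are interlocked in one ring, a single concerted ring-forming event can fix all their relative configurations. No stereocentre lies outside this array, so the absolute sense must come from a reagent or catalyst. Three groups are fragile: the 1,1-disubstituted alkene beside quaternary C5 (acid moves it into the ring, hydrogenation destroys it), the aryl sulfate monoester (acid-labile, polar, and sited on the more hindered of two neighbouring phenol oxygens), and the 5'-CH2OH para to O-2' (a quinone-methide precursor whenever O-2' is free). The feature that opens the route is that 5-CH3 and 8-CH3 are cis and 1,4-related across ring B. They can be tied together through sulfur as CH2–S–CH2, which turns C5=C6–C7=C8 into a locked s-cis cyclic diene (a 2,7-dihydrothiepine). C9=C10 then comes from an (E)-2-methyl enal hung on C5 through C1–C4.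

## Retrosynthesis

**Sulfate and arene protecting groups (36 ⇒ 35 ⇒ 34 ⇒ 33).** The O-2'–S bond is cut late. Sulfating a free catechol-benzyl alcohol would hit the less hindered O-3' and the primary alcohol first, so the sulfate is put on phenol **33**, where O-2' is the only free hydroxyl. O-3' is an allyl ether (it cannot migrate between catechol oxygens and leaves with Pd(PPh3)4 under mild base). The 5'-CH2O is a tert-butyldiphenylsilyl ether (leaves with fluoride). Both removals spare the sulfate and the alkene.

**Exocyclic alkene (33 ⇒ 32 ⇒ 31).** C4=CH2 is cut to the C4 ketone **32** (Wittig methylenation, regiospecific, unlike dehydration of a tertiary carbinol). The ketone comes from dioxolane **31**. One aqueous acid step frees the ketone and O-2' (methoxymethyl ether) before the alkene exists, so the alkene never meets acid.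

**Aryl–C11 bond (31 ⇒ 30 ⇒ 21 + 27).** The C11–C1' bond is cut to neopentyl aldehyde **21** and aryl bromide **27** (through aryllithium **28**). The carbinol oxygen is removed through xanthate **30**. Alkylating a C9 enolate with a benzyl halide would have to create C9 in that step; here C9 is already quaternary and carries CHO, so the aldehyde carbon is the natural handle. **27** comes from 5-bromovanillin **22** through **23**–**26**.

**Unmasking the methyls (21 ⇒ 20 ⇒ 19 ⇒ 18).** The 5- and 8-methyl groups are traced back to the two arms of a CH2–S–CH2 bridge, and C6–C7 to an alkene. Raney Ni does both on a small intermediate, before the arene arrives, so the allyl ether and the benzylic silyl ether never meet nickel. The aldehyde is parked as alcohol **19**/**20** and re-oxidised.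

**Key disconnection (18 ⇒ 17).** C5–C10 and C8–C9 are cut together. Aldehyde **18** is the intramolecular Diels–Alder adduct of **17**, a 3-substituted 2,7-dihydrothiepine carrying a ketal-interrupted tether to an (E)-2-methyl enal. An open (Z,Z)-dimethyl diene could not reach the s-cis form; the sulfide ring removes that penalty and holds both future methyl carbons in the inside positions. **17** has no stereocentre, so the forward step must set four centres and the absolute sense at once. A chiral boron Lewis acid that binds the aldehyde is asked to do this.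

**Enal (17 ⇒ 15 + 16; 15 ⇒ 14 ⇒ 13).** C9=C10 is cut by Wittig reaction of aldehyde **15** with the stabilised ylide **16**, which gives the (E)-geometry the cycloaddition needs. **15** comes from silyl ether **13** by desilylation and oxidation.

**Dihydrothiepine from a benzene ring (13 ⇒ 12 ⇒ 11 ⇒ 10 ⇒ 9 ⇒ 8).** The two C–S bonds are cut to (Z,Z)-diene diol **11**, activated as bis-mesylate **12**. The diene is traced to cis,cis-muconate **10** and half-ester **9**, and these to catechol **8** by cutting the ring bond between the two hydroxylated carbons. The aromatic ring guarantees the Z,Z geometry, and the two former C–OH carbons become the CH2S arms and finally the 5- and 8-methyl groups.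

**Tether and ketal (8 ⇒ 7 ⇒ 6 ⇒ 5 ⇒ 2 + 3; 2 ⇒ 1).** The C4 ketal is installed while C4 is still an aryl ketone (**6** ⇒ **7**), because a dienyl ketone could not be ketalised without isomerisation. Benzyl ethers protect the catechol through that acid step and leave by hydrogenolysis. The tether arrives as Grignard reagent **4** from bromide **3**, added to aldehyde **2**, which is one benzylation from 2,3-dihydroxybenzaldehyde **1**.

## Roads not taken

**Alternative 1:** No ring bond is cut. The 5- and 9-methyl groups are walked back to C4 and C10, leading to a sclareolide-derived 11-aryl-drim-8(12)-ene **A2**. Forward, strong acid (BF3·OEt2 or TfOH, cold) protonates the 8(12)-alkene; H9, 10-CH3, H5 and a 4-CH3 then shift in turn, and loss of a methyl proton should give the friedo skeleton **A1**.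
- Merits: the chiral pool supplies the absolute configuration, every shift is suprafacial and stereospecific, and the route is much shorter. In step economy and certainty of the absolute sense this road is better than the chosen one.
- Weak points for this target: the cascade must run through all four shifts and end by the least favoured proton loss. Stopping after two shifts at the tetrasubstituted 5(10)-alkene, ending at the endocyclic 3-ene, and Friedel–Crafts capture of the cations by the electron-rich arene are all downhill. The exocyclic alkene would also have to survive the acid that makes it. **A1** then still needs two aryl methyl ethers cleaved, an ester reduced and the two phenols told apart for sulfation.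
- Against it the chosen plan sets a C4=CH2 made regiospecifically under base from a ketone, and arene oxygens differentiated from the start.

**Alternative 2:** The C8–C9 bond is cut, leading to cyclohexane **A4** with a 1,1-disubstituted alkene at C9 and an (E)-crotonyl ketone on C5. Forward, Fe(acac)3 and PhSiH3 deliver a hydrogen atom to the alkene CH2, and the tertiary C9 radical adds 6-endo to C8 of the enone to give decalone **A3**.
- Merits: hydrogen-atom-transfer radical conjugate cyclisations of this kind are established and mild. The aryl-methyl group is already in place, so no benzylic deoxygenation is needed, and no sulfur is involved. In maturity of the key reaction this road is ahead of the chosen one.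
- Weak points: C8 and C9 are both new and are set by a stepwise radical addition whose facial preferences at the two centres are independent and hard to predict. **A4** must already hold the vicinal C5/C10 pair. **A3** keeps a C6 ketone that costs further steps to remove.
- Against it the chosen plan sets a concerted step in which the (E)-geometry and the endo rule tie C8, C9, C10 and C5 together.

**Alternative 3:** C9–C10 and C4–C5 are cut, leading to the acyclic dienyl malonate **A6**. Forward, trivalent manganese acetate Mn(OAc)3 makes the malonyl radical, which closes ring B 6-endo and then ring A 6-exo; Cu(OAc)2 oxidises the last radical to the alkene, giving **A5**.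
- Merits: both rings, the trans fusion, 5-CH3, 8-CH3 and the exocyclic C4=CH2 come from a simple chain in one operation with cheap reagents. In convergence on the carbocycle, and in delivering the alkene for free, it beats the chosen plan.
- Weak points: C9 emerges with two identical esters. One must become CH3 and the other CH2Ar with the correct configuration, which means differentiating an axial from an equatorial ester on a crowded quaternary carbon and then a multi-step reduction and arylation. The single C8 stereocentre must also relay facial control through a chair transition state.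
- Against it the chosen plan sets a C9 born with CH3 and CHO already distinct and correctly placed.

Key step: step 13

Assumption: the natural product is drawn as the free aryl hydrogen sulfate. The route delivers it as the sodium salt (the same compound in ionised form), and sulfate intermediates **34** and **35** are drawn as free acids although they are handled as ammonium salts.

## Route

Step 1
Reactants: 1 2,3-dihydroxybenzaldehyde
Product: 2 2,3-bis(benzyloxy)benzaldehyde
Conditions: BnBr, K2CO3, DMF, 60 °C
Reagents that add atoms: benzyl bromide BrCc1ccccc1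
Why: Williamson etherification of both phenols; benzyl ethers survive the later acid ketalisation and leave under neutral hydrogenolysis.

Step 2
Reactants: 2 2,3-bis(benzyloxy)benzaldehyde; 3 (4-bromobutoxy)(tert-butyl)dimethylsilane
Product: 5 rac-1-[2,3-bis(benzyloxy)phenyl]-5-[(tert-butyldimethylsilyl)oxy]pentan-1-ol, via Grignard reagent 4 (not isolated)
Conditions: Mg, THF, 40 °C; then 2, 0 °C; aq. NH4Cl
Reagents that add atoms: none
Why: Grignard addition to an aryl aldehyde brings in C1–C3 and the future C10 carbon; the carbinol centre is irrelevant because it is oxidised next.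

Step 3
Reactants: 5 rac-1-[2,3-bis(benzyloxy)phenyl]-5-[(tert-butyldimethylsilyl)oxy]pentan-1-ol
Product: 6 1-[2,3-bis(benzyloxy)phenyl]-5-[(tert-butyldimethylsilyl)oxy]pentan-1-one
Conditions: Dess–Martin periodinane, NaHCO3, CH2Cl2, rt
Reagents that add atoms: none
Why: Dess–Martin oxidation of a benzylic secondary alcohol; silyl and benzyl ethers are inert.

Step 4
Reactants: 6 1-[2,3-bis(benzyloxy)phenyl]-5-[(tert-butyldimethylsilyl)oxy]pentan-1-one
Product: 7 2-[2,3-bis(benzyloxy)phenyl]-2-{4-[(tert-butyldimethylsilyl)oxy]butyl}-1,3-dioxolane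
Conditions: (TMSOCH2)2, TMSOTf (cat.), CH2Cl2, −78 to −20 °C; pyridine quench
Reagents that add atoms: 1,2-bis(trimethylsilyloxy)ethane C[Si](C)(C)OCCO[Si](C)(C)C
Why: Silyl-triflate-catalysed ketalisation with the bis-silylated glycol is aprotic and cold, so the primary silyl ether survives. C4 is masked while it is still an aryl ketone, before the ring becomes an acid-sensitive diene.

Step 5
Reactants: 7 2-[2,3-bis(benzyloxy)phenyl]-2-{4-[(tert-butyldimethylsilyl)oxy]butyl}-1,3-dioxolane
Product: 8 3-(2-{4-[(tert-butyldimethylsilyl)oxy]butyl}-1,3-dioxolan-2-yl)benzene-1,2-diol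
Conditions: H2 (1 atm), Pd/C, EtOAc, Et3N (trace), rt
Reagents that add atoms: none
Why: Hydrogenolysis of aryl benzyl ethers; the trace of amine keeps the benzylic ketal from acid-assisted C–O hydrogenolysis. The air-sensitive catechol is used at once.

Step 6
Reactants: 8 3-(2-{4-[(tert-butyldimethylsilyl)oxy]butyl}-1,3-dioxolan-2-yl)benzene-1,2-diol
Product: 9 (2Z,4Z)-2-(2-{4-[(tert-butyldimethylsilyl)oxy]butyl}-1,3-dioxolan-2-yl)-6-methoxy-6-oxohexa-2,4-dienoic acid
Conditions: CuCl, pyridine, MeOH, O2 (1 atm), rt
Reagents that add atoms: dioxygen O=O; methanol CO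
Why: Copper-mediated intradiol cleavage of a catechol (o-quinone, methoxide addition, C–C scission) gives the cis,cis-muconic half-ester; the ring fixes both double bonds as Z, and the basic medium spares ketal and silyl ether. The half-ester is drawn with the ester remote from the ketal; either regioisomer converges in step 7.

Step 7
Reactants: 9 (2Z,4Z)-2-(2-{4-[(tert-butyldimethylsilyl)oxy]butyl}-1,3-dioxolan-2-yl)-6-methoxy-6-oxohexa-2,4-dienoic acid
Product: 10 dimethyl (2Z,4Z)-2-(2-{4-[(tert-butyldimethylsilyl)oxy]butyl}-1,3-dioxolan-2-yl)hexa-2,4-dienedioate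
Conditions: TMSCHN2, PhMe/MeOH, 0 °C
Reagents that add atoms: (trimethylsilyl)diazomethane C[Si](C)(C)C=[N+]=[N-]
Why: Neutral O-methylation of the acid avoids the acid or heat that would isomerise or lactonise a cis,cis-muconate.

Step 8
Reactants: 10 dimethyl (2Z,4Z)-2-(2-{4-[(tert-butyldimethylsilyl)oxy]butyl}-1,3-dioxolan-2-yl)hexa-2,4-dienedioate
Product: 11 (2E,4Z)-2-(2-{4-[(tert-butyldimethylsilyl)oxy]butyl}-1,3-dioxolan-2-yl)hexa-2,4-diene-1,6-diol (both CH2OH groups inside; the 2E label is a CIP change only)
Conditions: i-Bu2AlH, CH2Cl2, −78 °C; aq. potassium sodium tartrate (KNaC4H4O6)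
Reagents that add atoms: none
Why: 1,2-Reduction of dienoate esters by i-Bu2AlH at low temperature keeps both double-bond geometries.

Step 9
Reactants: 11 (2E,4Z)-2-(2-{4-[(tert-butyldimethylsilyl)oxy]butyl}-1,3-dioxolan-2-yl)hexa-2,4-diene-1,6-diol
Product: 13 tert-butyl{4-[2-(2,7-dihydrothiepin-3-yl)-1,3-dioxolan-2-yl]butoxy}dimethylsilane, via bis-mesylate 12 (not isolated)
Conditions: MsCl, Et3N, CH2Cl2, −40 °C; then Na2S·9H2O, DMF (dilute), 0 °C to rt
Reagents that add atoms: sodium sulfide [Na+].[Na+].[S-2]
Why: Double SN2 displacement of a bis-allylic electrophile by sulfide, the vinylogue of the 2,5-dihydrothiophene synthesis; the Z,Z-diene holds the two CH2 termini close, so the second alkylation closes the seven-membered ring.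

Step 10
Reactants: 13 tert-butyl{4-[2-(2,7-dihydrothiepin-3-yl)-1,3-dioxolan-2-yl]butoxy}dimethylsilane
Product: 14 4-[2-(2,7-dihydrothiepin-3-yl)-1,3-dioxolan-2-yl]butan-1-ol
Conditions: Bu4NF, THF, 0 °C to rt
Reagents that add atoms: none
Why: Fluoride cleavage of a primary silyl ether; diene, sulfide and ketal are inert.

Step 11
Reactants: 14 4-[2-(2,7-dihydrothiepin-3-yl)-1,3-dioxolan-2-yl]butan-1-ol
Product: 15 4-[2-(2,7-dihydrothiepin-3-yl)-1,3-dioxolan-2-yl]butanal
Conditions: SO3·pyridine, DMSO, i-Pr2NEt, CH2Cl2, 0 °C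
Reagents that add atoms: none
Why: Parikh–Doering oxidation; activated DMSO oxidises the alcohol without touching the dialkyl sulfide or the diene.

Step 12
Reactants: 15 4-[2-(2,7-dihydrothiepin-3-yl)-1,3-dioxolan-2-yl]butanal; 16 2-(triphenylphosphoranylidene)propanal
Product: 17 (2E)-6-[2-(2,7-dihydrothiepin-3-yl)-1,3-dioxolan-2-yl]-2-methylhex-2-enal
Conditions: PhMe, 70 °C
Reagents that add atoms: none
Why: Wittig reaction of a stabilised α-methyl formyl ylide with an aliphatic aldehyde should give the (E)-enal; the temperature is kept below that expected for the uncatalysed cycloaddition.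

Step 13
Reactants: 17 (2E)-6-[2-(2,7-dihydrothiepin-3-yl)-1,3-dioxolan-2-yl]-2-methylhex-2-enal
Product: 18 (5R,8S,9S,10S)-4,4-ethylenedioxy-9-methyl-5,8-(2-thiapropane-1,3-diyl)-Δ6-octalin-9-carbaldehyde (drimane numbering; CH2–S–CH2 bridge on the β face; 9β-CH3; 9α-CHO; 10α-H)
Conditions: (S)-1-(2-methylphenyl)-3,3-diphenyltetrahydro-1H,3H-pyrrolo[1,2-c][1,3,2]oxazaborole (C24H24BNO, 20 mol %), HN(SO2CF3)2 (18 mol %), CH2Cl2, −78 to −20 °C
Reagents that add atoms: none
Why: Proposed new method: an oxazaborolidinium-catalysed intramolecular Diels–Alder reaction has not been shown on a sulfur-bridged cyclic cis,cis-diene with a fully substituted terminus; the closest known reaction types are chiral boron Lewis-acid-catalysed intramolecular Diels–Alder reactions of (E)-2-methyl-2-enals with tethered acyclic dienes and thermal intramolecular cycloadditions onto cyclohexa- and cyclohepta-1,3-dienes. The N-protonated oxazaborolidine binds the aldehyde oxygen syn to the formyl hydrogen, which is held by the ring oxygen; this lowers the LUMO and fixes the s-trans enal over one phenyl group, and the locked s-cis diene C5=C6–C7=C8 then adds in a concerted, asynchronous [4+2] step with the tether-linked C5–C10 bond more advanced than C8–C9. Ring A closes as the tether ring (four-atom tether C1–C4, chair-like, fused at C5–C10) and ring B closes as the new cyclohexene, so the product is a bicyclo[3.2.2]nonene in which CH2–S–CH2, C6=C7 and C9–C10 are the three bridges between C5 and C8. Relative configuration follows from suprafacial addition: the inside CH2S arms on C5 and C8 stay cis, the (E)-geometry keeps CHO cis to H10 and 9-CH3 cis to C1, and the endo placement of CHO under C6=C7 with the tether exo puts CHO and H10 trans, and 9-CH3 cis, to the sulfur bridge, which is the 5β,8β,9β,10α array with a trans ring fusion. Absolute configuration rests on the catalyst: by the binding model for 2-substituted enals the S catalyst should shield the C9 Si face, so C8 bonds to the Re face of C9 (CHO, C10, CH3 clockwise), as 18 requires. The step needs endo over exo selectivity, which aldehyde activation and the chair tether should secure, and it needs the hard boron centre to prefer the aldehyde over the sulfide and ketal donors. Low temperature keeps the dihydrothiepine from 1,5-hydrogen shifts and the dienyl ketal from opening.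

Step 14
Reactants: 18 (5R,8S,9S,10S)-4,4-ethylenedioxy-9-methyl-5,8-(2-thiapropane-1,3-diyl)-Δ6-octalin-9-carbaldehyde
Product: 20 [(1'R,2'S,4a'S,8a'S)-1',2',4a'-trimethyloctahydro-1'H-spiro[1,3-dioxolane-2,5'-naphthalen]-1'-yl]methanol, via bridged sulfide alcohol 19 (not isolated)
Conditions: NaBH4, EtOH, 0 °C; then Raney Ni (W-2), H2 (1 atm), EtOH, 60 °C
Reagents that add atoms: none
Why: Borohydride reduction parks the aldehyde as the alcohol, then Raney nickel desulfurisation turns the two bridge CH2 groups into the 5- and 8-methyl groups and saturates C6=C7. No stereocentre is touched, and while the bridge is intact Bredt's rule forbids migration of the alkene toward C8.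

Step 15
Reactants: 20 [(1'R,2'S,4a'S,8a'S)-1',2',4a'-trimethyloctahydro-1'H-spiro[1,3-dioxolane-2,5'-naphthalen]-1'-yl]methanol
Product: 21 (1'R,2'S,4a'S,8a'S)-1',2',4a'-trimethyloctahydro-1'H-spiro[1,3-dioxolane-2,5'-naphthalene]-1'-carbaldehyde
Conditions: Dess–Martin periodinane, NaHCO3, CH2Cl2, rt
Reagents that add atoms: none
Why: Dess–Martin oxidation of a neopentyl alcohol; the aldehyde has no α-hydrogen and cannot epimerise.

Step 16
Reactants: 22 5-bromovanillin
Product: 23 3-bromo-4,5-dihydroxybenzaldehyde
Conditions: AlCl3, pyridine, CH2Cl2, reflux; aq. HCl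
Reagents that add atoms: none
Why: Chelation-assisted demethylation of an o-hydroxyaryl methyl ether by AlCl3–pyridine, the standard route from vanillins to protocatechualdehydes.

Step 17
Reactants: 23 3-bromo-4,5-dihydroxybenzaldehyde
Product: 24 3-bromo-5-hydroxy-4-(methoxymethoxy)benzaldehyde
Conditions: MOMCl (1 equiv), K2CO3 (1 equiv), acetone, 0 °C to rt
Reagents that add atoms: chloromethyl methyl ether COCCl
Why: Regioselective O-alkylation: the 4-OH is para to CHO and ortho to Br and therefore the more acidic, so one equivalent of base forms and alkylates that phenoxide.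

Step 18
Reactants: 24 3-bromo-5-hydroxy-4-(methoxymethoxy)benzaldehyde
Product: 25 3-bromo-4-(methoxymethoxy)-5-(prop-2-en-1-yloxy)benzaldehyde
Conditions: allyl bromide, K2CO3, DMF, rt
Reagents that add atoms: allyl bromide C=CCBr
Why: Williamson etherification of the remaining phenol; the allyl group is non-migrating and removable at the end under neutral to basic conditions.

Step 19
Reactants: 25 3-bromo-4-(methoxymethoxy)-5-(prop-2-en-1-yloxy)benzaldehyde
Product: 26 [3-bromo-4-(methoxymethoxy)-5-(prop-2-en-1-yloxy)phenyl]methanol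
Conditions: NaBH4, MeOH, 0 °C
Reagents that add atoms: none
Why: Borohydride reduction of an aryl aldehyde.

Step 20
Reactants: 26 [3-bromo-4-(methoxymethoxy)-5-(prop-2-en-1-yloxy)phenyl]methanol
Product: 27 {[3-bromo-4-(methoxymethoxy)-5-(prop-2-en-1-yloxy)phenyl]methoxy}(tert-butyl)diphenylsilane
Conditions: TBDPSCl, imidazole, DMF, rt
Reagents that add atoms: tert-butyl(chloro)diphenylsilane CC(C)(C)[Si](Cl)(c1ccccc1)c1ccccc1
Why: Silylation of the primary alcohol; the diphenyl-tert-butylsilyl ether is chosen for its resistance to the aqueous acid of step 23.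

Step 21
Reactants: 21 (1'R,2'S,4a'S,8a'S)-1',2',4a'-trimethyloctahydro-1'H-spiro[1,3-dioxolane-2,5'-naphthalene]-1'-carbaldehyde; 27 {[3-bromo-4-(methoxymethoxy)-5-(prop-2-en-1-yloxy)phenyl]methoxy}(tert-butyl)diphenylsilane
Product: 30 O-{aryl[(5S,8S,9R,10S)-4,4-ethylenedioxy-5,8,9-trimethyl-trans-decalin-9-yl]methyl} S-methyl carbonodithioate (C11 epimers), via aryllithium 28 (not isolated), via lithium alkoxide 29 (not isolated)
Conditions: 27, t-BuLi (2 equiv), THF, −78 °C; 21, −78 to 0 °C; CS2, 0 °C to rt; MeI
Reagents that add atoms: carbon disulfide S=C=S; iodomethane CI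
Why: Bromine–lithium exchange ortho to the methoxymethoxy group, 1,2-addition of the aryllithium to the neopentyl aldehyde, and trapping of the alkoxide as the xanthate in the same flask; the new C11 centre is not controlled because it is removed next.

Step 22
Reactants: 30 O-{aryl[(5S,8S,9R,10S)-4,4-ethylenedioxy-5,8,9-trimethyl-trans-decalin-9-yl]methyl} S-methyl carbonodithioate
Product: 31 (5S,8S,9R,10S)-9-{[3-(allyloxy)-5-{[(tert-butyldiphenylsilyl)oxy]methyl}-2-(methoxymethoxy)phenyl]methyl}-5,8,9-trimethyl-trans-decalin-4-one ethylene ketal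
Conditions: Bu3SnH, AIBN (cat.), PhMe, 100 °C
Reagents that add atoms: none
Why: Barton–McCombie deoxygenation through the benzylic C11 radical; ketal, ethers and the allyl group are spectators.

Step 23
Reactants: 31 (5S,8S,9R,10S)-9-{[3-(allyloxy)-5-{[(tert-butyldiphenylsilyl)oxy]methyl}-2-(methoxymethoxy)phenyl]methyl}-5,8,9-trimethyl-trans-decalin-4-one ethylene ketal
Product: 32 (5S,8S,9R,10S)-9-{[3-(allyloxy)-5-{[(tert-butyldiphenylsilyl)oxy]methyl}-2-hydroxyphenyl]methyl}-5,8,9-trimethyl-trans-decalin-4-one
Conditions: 3 M aq. HCl, THF, 40 °C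
Reagents that add atoms: water O
Why: Acid hydrolysis frees the C4 ketone and the O-2' phenol together while no alkene is present; the phenol has no free ortho or para position for the released formaldehyde, and the bulky silyl ether and the allyl ether resist dilute acid.

Step 24
Reactants: 32 (5S,8S,9R,10S)-9-{[3-(allyloxy)-5-{[(tert-butyldiphenylsilyl)oxy]methyl}-2-hydroxyphenyl]methyl}-5,8,9-trimethyl-trans-decalin-4-one
Product: 33 2-(allyloxy)-4-{[(tert-butyldiphenylsilyl)oxy]methyl}-6-{[(1R,2S,4aS,8aS)-1,2,4a-trimethyl-5-methylidenedecahydronaphthalen-1-yl]methyl}phenol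
Conditions: Ph3PCH3Br, KOt-Bu (excess), PhMe, 80 °C
Reagents that add atoms: methyltriphenylphosphonium bromide C[P+](c1ccccc1)(c1ccccc1)c1ccccc1.[Br-]
Why: Wittig methylenation of the hindered C4 ketone places the alkene regiospecifically in the exocyclic position under base; excess ylide accommodates the phenoxide.

Step 25
Reactants: 33 2-(allyloxy)-4-{[(tert-butyldiphenylsilyl)oxy]methyl}-6-{[(1R,2S,4aS,8aS)-1,2,4a-trimethyl-5-methylidenedecahydronaphthalen-1-yl]methyl}phenol
Product: 34 2-(allyloxy)-4-{[(tert-butyldiphenylsilyl)oxy]methyl}-6-{[(1R,2S,4aS,8aS)-1,2,4a-trimethyl-5-methylidenedecahydronaphthalen-1-yl]methyl}phenyl hydrogen sulfate (pyridinium salt)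
Conditions: SO3·pyridine, pyridine, 50 °C
Reagents that add atoms: sulfur trioxide–pyridine complex [O-]S(=O)(=O)[n+]1ccccc1
Why: O-Sulfation of the only free hydroxyl; the neighbouring allyl ether cannot migrate, so the sulfate is fixed on O-2'.

Step 26
Reactants: 34 2-(allyloxy)-4-{[(tert-butyldiphenylsilyl)oxy]methyl}-6-{[(1R,2S,4aS,8aS)-1,2,4a-trimethyl-5-methylidenedecahydronaphthalen-1-yl]methyl}phenyl hydrogen sulfate
Product: 35 2-(allyloxy)-4-(hydroxymethyl)-6-{[(1R,2S,4aS,8aS)-1,2,4a-trimethyl-5-methylidenedecahydronaphthalen-1-yl]methyl}phenyl hydrogen sulfate (tetrabutylammonium salt)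
Conditions: Bu4NF, THF, rt
Reagents that add atoms: none
Why: Fluoride desilylation; aryl sulfate monoesters are stable to fluoride, and the tetrabutylammonium salt is soluble in organic solvents.

Step 27
Reactants: 35 2-(allyloxy)-4-(hydroxymethyl)-6-{[(1R,2S,4aS,8aS)-1,2,4a-trimethyl-5-methylidenedecahydronaphthalen-1-yl]methyl}phenyl hydrogen sulfate
Product: 36 2-hydroxy-4-(hydroxymethyl)-6-{[(1R,2S,4aS,8aS)-1,2,4a-trimethyl-5-methylidenedecahydronaphthalen-1-yl]methyl}phenyl hydrogen sulfate (CNP0353860.3; isolated as the sodium salt)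
Conditions: Pd(PPh3)4 (5 mol %), K2CO3, MeOH, rt; Na+-form ion-exchange resin
Reagents that add atoms: none
Why: Zerovalent-palladium-catalysed transfer of the aryl allyl group to methoxide (π-allyl chemistry); no hydride or acid is present, so the sulfate and the 1,1-disubstituted alkene are untouched.

## Compound list

1 | 2,3-dihydroxybenzaldehyde | O=Cc1cccc(O)c1O | starting material
2 | 2,3-bis(benzyloxy)benzaldehyde | O=Cc1cccc(OCc2ccccc2)c1OCc1ccccc1 | intermediate
3 | (4-bromobutoxy)(tert-butyl)dimethylsilane | CC(C)(C)[Si](C)(C)OCCCCBr | starting material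
4 | {4-[(tert-butyldimethylsilyl)oxy]butyl}magnesium bromide | CC(C)(C)[Si](C)(C)OCCCC[Mg]Br | intermediate
5 | rac-1-[2,3-bis(benzyloxy)phenyl]-5-[(tert-butyldimethylsilyl)oxy]pentan-1-ol | CC(C)(C)[Si](C)(C)OCCCCC(O)c1cccc(OCc2ccccc2)c1OCc1ccccc1 | intermediate
6 | 1-[2,3-bis(benzyloxy)phenyl]-5-[(tert-butyldimethylsilyl)oxy]pentan-1-one | CC(C)(C)[Si](C)(C)OCCCCC(=O)c1cccc(OCc2ccccc2)c1OCc1ccccc1 | intermediate
7 | 2-[2,3-bis(benzyloxy)phenyl]-2-{4-[(tert-butyldimethylsilyl)oxy]butyl}-1,3-dioxolane | CC(C)(C)[Si](C)(C)OCCCCC1(OCCO1)c1cccc(OCc2ccccc2)c1OCc1ccccc1 | intermediate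
8 | 3-(2-{4-[(tert-butyldimethylsilyl)oxy]butyl}-1,3-dioxolan-2-yl)benzene-1,2-diol | CC(C)(C)[Si](C)(C)OCCCCC1(OCCO1)c1cccc(O)c1O | intermediate
9 | (2Z,4Z)-2-(2-{4-[(tert-butyldimethylsilyl)oxy]butyl}-1,3-dioxolan-2-yl)-6-methoxy-6-oxohexa-2,4-dienoic acid | COC(=O)/C=C\C=C(/C(O)=O)C1(CCCCO[Si](C)(C)C(C)(C)C)OCCO1 | intermediate
10 | dimethyl (2Z,4Z)-2-(2-{4-[(tert-butyldimethylsilyl)oxy]butyl}-1,3-dioxolan-2-yl)hexa-2,4-dienedioate | COC(=O)/C=C\C=C(/C(=O)OC)C1(CCCCO[Si](C)(C)C(C)(C)C)OCCO1 | intermediate
11 | (2E,4Z)-2-(2-{4-[(tert-butyldimethylsilyl)oxy]butyl}-1,3-dioxolan-2-yl)hexa-2,4-diene-1,6-diol | OC/C=C\C=C(/CO)C1(CCCCO[Si](C)(C)C(C)(C)C)OCCO1 | intermediate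
12 | (2E,4Z)-2-(2-{4-[(tert-butyldimethylsilyl)oxy]butyl}-1,3-dioxolan-2-yl)hexa-2,4-diene-1,6-diyl dimethanesulfonate | CS(=O)(=O)OC/C=C\C=C(/COS(C)(=O)=O)C1(CCCCO[Si](C)(C)C(C)(C)C)OCCO1 | intermediate
13 | tert-butyl{4-[2-(2,7-dihydrothiepin-3-yl)-1,3-dioxolan-2-yl]butoxy}dimethylsilane | CC(C)(C)[Si](C)(C)OCCCCC1(OCCO1)C1=CC=CCSC1 | intermediate
14 | 4-[2-(2,7-dihydrothiepin-3-yl)-1,3-dioxolan-2-yl]butan-1-ol | OCCCCC1(OCCO1)C1=CC=CCSC1 | intermediate
15 | 4-[2-(2,7-dihydrothiepin-3-yl)-1,3-dioxolan-2-yl]butanal | O=CCCCC1(OCCO1)C1=CC=CCSC1 | intermediate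
16 | 2-(triphenylphosphoranylidene)propanal | CC(C=O)=P(c1ccccc1)(c1ccccc1)c1ccccc1 | starting material
17 | (2E)-6-[2-(2,7-dihydrothiepin-3-yl)-1,3-dioxolan-2-yl]-2-methylhex-2-enal | O=C/C(C)=C/CCCC1(OCCO1)C1=CC=CCSC1 | intermediate
18 | (5R,8S,9S,10S)-4,4-ethylenedioxy-9-methyl-5,8-(2-thiapropane-1,3-diyl)-Δ6-octalin-9-carbaldehyde (drimane numbering; sulfide bridge β, 9β-CH3, 9α-CHO, 10α-H) | O1CCOC12CCC[C@H]3[C@](C)(C=O)[C@@H](CSC4)C=C[C@]234 | intermediate
19 | [(5R,8S,9S,10S)-4,4-ethylenedioxy-9-methyl-5,8-(2-thiapropane-1,3-diyl)-Δ6-octalin-9-yl]methanol | O1CCOC12CCC[C@H]3[C@](C)(CO)[C@@H](CSC4)C=C[C@]234 | intermediate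
20 | [(1'R,2'S,4a'S,8a'S)-1',2',4a'-trimethyloctahydro-1'H-spiro[1,3-dioxolane-2,5'-naphthalen]-1'-yl]methanol (5β,8β,9β-trimethyl, 10α-H) | O1CCOC12CCC[C@H]3[C@](C)(CO)[C@@H](C)CC[C@]23C | intermediate
21 | (1'R,2'S,4a'S,8a'S)-1',2',4a'-trimethyloctahydro-1'H-spiro[1,3-dioxolane-2,5'-naphthalene]-1'-carbaldehyde | O1CCOC12CCC[C@H]3[C@](C)(C=O)[C@@H](C)CC[C@]23C | intermediate
22 | 5-bromovanillin (3-bromo-4-hydroxy-5-methoxybenzaldehyde) | COc1cc(C=O)cc(Br)c1O | starting material
23 | 3-bromo-4,5-dihydroxybenzaldehyde | O=Cc1cc(O)c(O)c(Br)c1 | intermediate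
24 | 3-bromo-5-hydroxy-4-(methoxymethoxy)benzaldehyde | O=Cc1cc(O)c(OCOC)c(Br)c1 | intermediate
25 | 3-bromo-4-(methoxymethoxy)-5-(prop-2-en-1-yloxy)benzaldehyde | O=Cc1cc(OCC=C)c(OCOC)c(Br)c1 | intermediate
26 | [3-bromo-4-(methoxymethoxy)-5-(prop-2-en-1-yloxy)phenyl]methanol | OCc1cc(OCC=C)c(OCOC)c(Br)c1 | intermediate
27 | {[3-bromo-4-(methoxymethoxy)-5-(prop-2-en-1-yloxy)phenyl]methoxy}(tert-butyl)diphenylsilane | C=CCOc1cc(CO[Si](c2ccccc2)(c2ccccc2)C(C)(C)C)cc(Br)c1OCOC | intermediate
28 | [3-(allyloxy)-5-{[(tert-butyldiphenylsilyl)oxy]methyl}-2-(methoxymethoxy)phenyl]lithium | C=CCOc1cc(CO[Si](c2ccccc2)(c2ccccc2)C(C)(C)C)cc([Li])c1OCOC | intermediate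
29 | lithium aryl[(5S,8S,9R,10S)-4,4-ethylenedioxy-5,8,9-trimethyl-trans-decalin-9-yl]methanolate (C11 epimers; aryl as in 28) | O1CCOC12CCC[C@H]3[C@](C)(C(O[Li])c4cc(CO[Si](c5ccccc5)(c5ccccc5)C(C)(C)C)cc(OCC=C)c4OCOC)[C@@H](C)CC[C@]23C | intermediate
30 | O-{aryl[(5S,8S,9R,10S)-4,4-ethylenedioxy-5,8,9-trimethyl-trans-decalin-9-yl]methyl} S-methyl carbonodithioate (C11 epimers) | O1CCOC12CCC[C@H]3[C@](C)(C(OC(=S)SC)c4cc(CO[Si](c5ccccc5)(c5ccccc5)C(C)(C)C)cc(OCC=C)c4OCOC)[C@@H](C)CC[C@]23C | intermediate
31 | (5S,8S,9R,10S)-9-{[3-(allyloxy)-5-{[(tert-butyldiphenylsilyl)oxy]methyl}-2-(methoxymethoxy)phenyl]methyl}-5,8,9-trimethyl-trans-decalin-4-one ethylene ketal | O1CCOC12CCC[C@H]3[C@](C)(Cc4cc(CO[Si](c5ccccc5)(c5ccccc5)C(C)(C)C)cc(OCC=C)c4OCOC)[C@@H](C)CC[C@]23C | intermediate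
32 | (5S,8S,9R,10S)-9-{[3-(allyloxy)-5-{[(tert-butyldiphenylsilyl)oxy]methyl}-2-hydroxyphenyl]methyl}-5,8,9-trimethyl-trans-decalin-4-one | O=C1CCC[C@H]2[C@](C)(Cc3cc(CO[Si](c4ccccc4)(c4ccccc4)C(C)(C)C)cc(OCC=C)c3O)[C@@H](C)CC[C@]12C | intermediate
33 | 2-(allyloxy)-4-{[(tert-butyldiphenylsilyl)oxy]methyl}-6-{[(1R,2S,4aS,8aS)-1,2,4a-trimethyl-5-methylidenedecahydronaphthalen-1-yl]methyl}phenol | C=C1CCC[C@H]2[C@](C)(Cc3cc(CO[Si](c4ccccc4)(c4ccccc4)C(C)(C)C)cc(OCC=C)c3O)[C@@H](C)CC[C@]12C | intermediate
34 | 2-(allyloxy)-4-{[(tert-butyldiphenylsilyl)oxy]methyl}-6-{[(1R,2S,4aS,8aS)-1,2,4a-trimethyl-5-methylidenedecahydronaphthalen-1-yl]methyl}phenyl hydrogen sulfate | C=C1CCC[C@H]2[C@](C)(Cc3cc(CO[Si](c4ccccc4)(c4ccccc4)C(C)(C)C)cc(OCC=C)c3OS(=O)(=O)O)[C@@H](C)CC[C@]12C | intermediate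
35 | 2-(allyloxy)-4-(hydroxymethyl)-6-{[(1R,2S,4aS,8aS)-1,2,4a-trimethyl-5-methylidenedecahydronaphthalen-1-yl]methyl}phenyl hydrogen sulfate | C=C1CCC[C@H]2[C@](C)(Cc3cc(CO)cc(OCC=C)c3OS(=O)(=O)O)[C@@H](C)CC[C@]12C | intermediate
36 | 2-hydroxy-4-(hydroxymethyl)-6-{[(1R,2S,4aS,8aS)-1,2,4a-trimethyl-5-methylidenedecahydronaphthalen-1-yl]methyl}phenyl hydrogen sulfate (CNP0353860.3) | C=C1CCC[C@H]2[C@](C)(Cc3cc(CO)cc(O)c3OS(=O)(=O)O)[C@@H](C)CC[C@]12C | target

## Step count and risk

Total: 27 steps. Longest linear sequence: 22 steps (steps 1–15 and 21–27); the arene branch (steps 16–20) has 5 steps.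

**Step 13 (key step, proposed new method).**
- What may go wrong: the catalyst may be held by the sulfide or the ketal oxygens so that turnover stalls. Facial discrimination on the α,β-disubstituted enal may be low. The puckered seven-membered diene with its fully substituted C5 terminus may react so slowly that ketal ionisation, 1,5-hydrogen shift in the dihydrothiepine, or the exo (cis-fused) pathway compete.
- Fallback (catalyst control replaced by classical resolution, using only an uncatalysed thermal cycloaddition and known carbonyl chemistry): **17** is heated in toluene in a sealed tube with a radical inhibitor to give the racemic adduct F1. Condensation of F1 with (1R,2R)-N,N'-dimethyl-1,2-diphenylethane-1,2-diamine over molecular sieves gives the two diastereomeric aminals, the wanted aminal F2 and the aminal of the enantiomeric adduct F3. These are separated by chromatography, and brief treatment of F2 with dilute aqueous acid returns the route to **18**.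

**Step 9.**
- What may go wrong: after the first displacement the thiolate may close by SN2' to a five-membered vinyl-dihydrothiophene, or alkylate a second molecule, and the bis-allylic mesylate may ionise before sulfide arrives.
- Fallback (the ring is closed through an S–S bond and then contracted): diol **11** is mesylated to **12** as before and treated with KSAc to give the bis(thioacetate) F4 by two clean intermolecular SN2 steps. K2CO3 in MeOH frees the dithiol F5, which I2 oxidises under high dilution to the eight-membered cyclic disulfide F6. Tris(diethylamino)phosphine then extrudes one sulfur atom and gives **13**.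

**Step 6.**
- What may go wrong: the bulky ortho ketal may slow formation or cleavage of the o-quinone, the neighbouring phenol may assist loss of the ketal, and the cis,cis half-ester may lactonise or isomerise on acidic work-up.
- Fallback (two-stage oxidation with a different oxidant, ending at the diester): catechol **8** is oxidised with NaIO4 to the isolable o-quinone F7, which tetravalent lead acetate Pb(OAc)4 in MeOH/PhMe cleaves directly to the dimethyl cis,cis-muconate **10**.

**Step 14.**
- What may go wrong: once the C–S bonds are broken, the C6=C7 double bond may migrate toward C8 on the nickel surface before it is saturated, which would erode the C8 configuration. Desulfurisation may also stop at a thiol.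
- Fallback (the alkene is removed before the bridge): **18** is reduced with NaBH4 and alcohol **19** is isolated. Diimide, generated from 2-nitrobenzenesulfonyl hydrazide and Et3N, saturates the strained bicyclic alkene without touching sulfur and gives the saturated bridged sulfide alcohol F8. Raney Ni then only has to cleave C–S bonds and gives **20**.

**Step 23.**
- What may go wrong: the aqueous acid needed for the hindered C4 ketal may also remove the silyl ether and ionise the benzylic position para to the freed phenol, leading to oligomers.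
- Fallback (order changed, and the phenol unmasked without protic acid): **31** is trans-ketalised with pyridinium p-toluenesulfonate in wet acetone to the ketone with the methoxymethyl ether retained, F9. Wittig methylenation gives the alkene F10. TMSOTf with 2,2'-bipyridyl in CH2Cl2, followed by water, then removes the aryl methoxymethyl group under buffered conditions and gives **33**.

## Further compounds

F1 | step 13 | racemic 18 (both enantiomers of the adduct) | O1CCOC12CCC[C@H]3[C@](C)(C=O)[C@@H](CSC4)C=C[C@]234.O1CCOC12CCC[C@@H]3[C@@](C)(C=O)[C@H](CSC4)C=C[C@@]234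
F2 | step 13 | (4R,5R)-1,3-dimethyl-4,5-diphenylimidazolidin-2-yl aminal of 18 | O1CCOC12CCC[C@H]3[C@](C)(C5N(C)[C@H](c6ccccc6)[C@@H](c6ccccc6)N5C)[C@@H](CSC4)C=C[C@]234
F3 | step 13 | (4R,5R)-1,3-dimethyl-4,5-diphenylimidazolidin-2-yl aminal of the enantiomer of 18 | O1CCOC12CCC[C@@H]3[C@@](C)(C5N(C)[C@H](c6ccccc6)[C@@H](c6ccccc6)N5C)[C@H](CSC4)C=C[C@@]234
F4 | step 9 | S,S'-[(2Z,4Z)-2-(2-{4-[(tert-butyldimethylsilyl)oxy]butyl}-1,3-dioxolan-2-yl)hexa-2,4-diene-1,6-diyl] diethanethioate | CC(=O)SC/C=C\C=C(/CSC(C)=O)C1(CCCCO[Si](C)(C)C(C)(C)C)OCCO1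
F5 | step 9 | (2Z,4Z)-2-(2-{4-[(tert-butyldimethylsilyl)oxy]butyl}-1,3-dioxolan-2-yl)hexa-2,4-diene-1,6-dithiol | SC/C=C\C=C(/CS)C1(CCCCO[Si](C)(C)C(C)(C)C)OCCO1
F6 | step 9 | tert-butyl{4-[2-(3,8-dihydro-1,2-dithiocin-4-yl)-1,3-dioxolan-2-yl]butoxy}dimethylsilane | CC(C)(C)[Si](C)(C)OCCCCC1(OCCO1)C1=CC=CCSSC1
F7 | step 6 | 3-(2-{4-[(tert-butyldimethylsilyl)oxy]butyl}-1,3-dioxolan-2-yl)cyclohexa-3,5-diene-1,2-dione | CC(C)(C)[Si](C)(C)OCCCCC1(OCCO1)C1=CC=CC(=O)C1=O
F8 | step 14 | [(5R,8S,9S,10S)-4,4-ethylenedioxy-9-methyl-5,8-(2-thiapropane-1,3-diyl)decalin-9-yl]methanol | O1CCOC12CCC[C@H]3[C@](C)(CO)[C@@H](CSC4)CC[C@]234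
F9 | step 23 | (5S,8S,9R,10S)-9-{[3-(allyloxy)-5-{[(tert-butyldiphenylsilyl)oxy]methyl}-2-(methoxymethoxy)phenyl]methyl}-5,8,9-trimethyl-trans-decalin-4-one | O=C1CCC[C@H]2[C@](C)(Cc3cc(CO[Si](c4ccccc4)(c4ccccc4)C(C)(C)C)cc(OCC=C)c3OCOC)[C@@H](C)CC[C@]12C
F10 | step 23 | tert-butyl{[3-(allyloxy)-4-(methoxymethoxy)-5-{[(1R,2S,4aS,8aS)-1,2,4a-trimethyl-5-methylidenedecahydronaphthalen-1-yl]methyl}phenyl]methoxy}diphenylsilane | C=C1CCC[C@H]2[C@](C)(Cc3cc(CO[Si](c4ccccc4)(c4ccccc4)C(C)(C)C)cc(OCC=C)c3OCOC)[C@@H](C)CC[C@]12C
A1 | alternative 1 | methyl 3,4-dimethoxy-5-{[(1R,2S,4aS,8aS)-1,2,4a-trimethyl-5-methylidenedecahydronaphthalen-1-yl]methyl}benzoate | C=C1CCC[C@H]2[C@](C)(Cc3cc(C(=O)OC)cc(OC)c3OC)[C@@H](C)CC[C@]12C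
A2 | alternative 1 | methyl 3-[(drim-8(12)-en-11-yl)]-4,5-dimethoxybenzoate (5α-H, 9α-H, 10β-CH3) | C=C1CC[C@H]2C(C)(C)CCC[C@]2(C)[C@H]1Cc1cc(C(=O)OC)cc(OC)c1OC
A3 | alternative 2 | trans-decalin-6-one 4-ethylene ketal with 5β,8β,9β-methyl groups and the 9α-arylmethyl group | O1CCOC12CCC[C@H]3[C@](C)(Cc4cc(CO[Si](C)(C)C(C)(C)C)cc(OCOC)c4OCOC)[C@@H](C)CC(=O)[C@]23C
A4 | alternative 2 | (E)-crotonyl ketone on C5 of a cyclohexanone ketal with a 3-arylprop-1-en-2-yl group on C10 | O1CCOC12CCC[C@@H](C(=C)Cc3cc(CO[Si](C)(C)C(C)(C)C)cc(OCOC)c3OCOC)[C@]2(C)C(=O)/C=C/C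
A5 | alternative 3 | dimethyl (2S,4aS,8aR)-2,4a-dimethyl-5-methylideneoctahydronaphthalene-1,1(2H)-dicarboxylate | C=C1CCC[C@H]2C(C(=O)OC)(C(=O)OC)[C@@H](C)CC[C@]12C
A6 | alternative 3 | dimethyl 2-[(2S,5E)-5-methylundeca-5,10-dien-2-yl]propanedioate | COC(=O)C(C(=O)OC)[C@@H](C)CC/C(C)=C/CCCC=C
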